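Counting Z is the easy step: a D holds one Z and an X holds two. So I follow one J. It takes one Z to become D, and at the fork it stays or takes a second.

| flask | J | Z | remark | time |
|---|---|---|---|---|
| Sunday's | 0.32 M | 0.26 M | run made earlier |  |
| Friday's | 0.32 M | 0.58 M | run made earlier |  |
| green | 0.32 M | 0.384 M |  | 12 h |
| ochre | 0.32 M | 0.384 M |  | 25 h |

| run | time / h | D / % | J / % | X / % |
|---|---|---|---|---|
| Sunday's | 1.00 | 0.8 | 100.1 | 0 |
| Sunday's | 3.00 | 5.1 | 95.2 | 0 |
| Sunday's | 5.00 | 10.4 | 88.3 | 0.8 |
| Sunday's | 8.00 | 17.0 | 80.4 | 3.1 |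
| Sunday's | 12.0 | 22.0 | 69.9 | 7.5 |
| Sunday's | 15.0 | 25.7 | 62.5 | 11.6 |
| Friday's | 1.00 | 0.4 | 99.0 | 0.1 |
| Friday's | 2.00 | 2.7 | 98.0 | 0.8 |
| Friday's | 3.00 | 4.0 | 93.9 | 0.3 |
| Friday's | 5.00 | 9.7 | 89.7 | 1.2 |
| Friday's | 8.00 | 16.5 | 80.0 | 2.9 |
| Friday's | 15.0 | 25.7 | 62.7 | 12.2 |

(each reading ± 0.5 percentage points)

- as a solid, counted per litre of solution: Z
- the earlier runs were read with a standard deviation of 0.5 percentage points
- candidate steps: J + Q -> D; Q + D -> X; Z <-> Q
- at the start none of Z is in solution

* which of these there is most of at the end, counted by the J in it, green (D / J / X)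
* which of these there is most of at the end, counted by the J in it, ochre (D / J / X)
* final amount of the leader among these, as a percentage of the J charged, in green
* final amount of the leader among these, as a percentage of the J charged, in ochre

Which number must I know well? The Z charge does not show in the readings: at 15.0 h, J reads 62.5 % with 0.26 M of Z in Sunday's run and 62.7 % with 0.58 M in Friday's, a gap inside the scatter of 0.5 percentage points. Time does show. Sunday's J between 5.00 h and 15.0 h gives a loss rate of 0.0346 /h. What must hold is the stock, so I reckon the Z bill: the J charge times the sum of D and two X. In Sunday's run at 15.0 h the Z bill reads 0.156 M.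

Ochre's J at 25 h: 62.5 % × exp(−0.0346 /h × 10.0 h) = 44.2 %

Z per J lost, Sunday's run at 15.0 h: 1.31, and the fork allows two at most.

Ochre's bill: from 0.234 M to 0.357 M, against a charge of 0.384 M.

So ochre's bill stays below its charge, and I keep the loss rate, though the bill leaves out Z dissolved as Q, which the readings do not show. Green at 12 h should read like Sunday's 69.9 %.

The forecast names J as leader in green at 70 % and J in ochre at 44.5 %: “so saturation probably just holds”.

The flasks give J at 70.1 % in green and J at 43.2 % in ochre. At 25.0 h, ochre still holds 18.8 % of its Z charge as solid. Ochre's bill comes to 0.271 M, which leaves 0.113 M of the charge; that matches solid Z of 0.0722 M plus Q at 0.0410 M.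

    J + Q → D (k = 0.963 /M/h)
    Q + D → X (k = 1.50 /M/h)
    Z ⇌ Q, rate k3*(cs3 - [Q]) while solid is left; crystals form when [Q] > cs3 (solubility = 0.130 M, k = 0.131 /h)

A neighbour of ochre has 0.15 M of Z, less than Sunday's bill. If that neighbour's bill takes up its charge at Sunday's 1.31 of Z per J lost, its J comes to about 64.2 %. That neighbour shows J at 64.0 % at 25.0 h, with Z, the limiting reagent, at 0 % and Q at 4.92 × 10⁻⁴ M.

(The runs were generated by integration on assumed constants; the scatter is artificial.)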